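**Retrosynthetic overview**
1. The last cuts are the two benzyl groups (hydrogenolysis) and then the depside ester C(=O)–O4'. This gives ring A as acid chloride 23, made from purchased methyl olivetolate 19, and ring B as phenol 17.
2. Feature used: ring B carries C1' CO2H, C2' OMe, C3' H, C4' O-acyl, C5' H and C6' pentyl. The oxygen-bearing C4' lies between the two unsubstituted carbons C3' and C5', so C4' and its oxygen are removed together as carbon monoxide 13, cutting C3'–C4' and C4'–C5'.
3. What remains is the open chain C3'–C2'–C1'–C6'–C5', pentadienyl acetate 12, which already holds OMe, CO2Bn and pentyl. It is cut at C1'–C6' (Suzuki) into iodo enol ether 8 (from 1 and 2) and boronate 11 (from 9).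
4. The C3' oxygen enters as acetate by displacement of chloride and is never a free hydroxyl. A free hydroxyl would lie cis to the ester and lactonise.
5. Ring order: ring A is bought as an arene. Ring B is the only ring built, in step 7.

Key step: step 7

Assumption: the ester and the CH2X group are taken to stay cis to each other from enol ether 5 through iodination and coupling (retention), so 8 is drawn Z and 12 is drawn E. Any geometric isomer formed alongside is carried on unseparated, because step 7 erases this geometry.

**Step 1**
Reactants: 1 ethyl 4-chloroacetoacetate; 2 benzyl alcohol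
Product: 3 benzyl 4-chloro-3-oxobutanoate
Conditions: toluene, reflux, EtOH distilled off, no catalyst
Reagents that add atoms: none
Why: Thermal transesterification of a β-keto ester is driven by removal of ethanol, and in the absence of base the chloromethyl ketone is left alone.

**Step 2**
Reactants: 3 benzyl 4-chloro-3-oxobutanoate
Product: 5 benzyl (E)-4-chloro-3-methoxybut-2-enoate, via dimethyl ketal 4 (not isolated)
Conditions: HC(OMe)3 (2 equiv), cat. H2SO4, 25 °C; then cat. p-TsOH, toluene, 90 °C, MeOH distilled off
Reagents that add atoms: trimethyl orthoformate, COC(OC)OC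
Why: Orthoester ketalisation followed by acid-catalysed loss of methanol should give the conjugated enol ether as the equilibrated E isomer (OMe trans to the ester), as is usual for alkyl 4-chloroacetoacetates, and it also blocks the acidic C2 methylene before step 3.

**Step 3**
Reactants: 5 benzyl (E)-4-chloro-3-methoxybut-2-enoate
Product: 6 benzyl (E)-4-acetoxy-3-methoxybut-2-enoate
Conditions: KOAc (1.5 equiv), cat. Bu4NI, DMF, 40 °C
Reagents that add atoms: potassium acetate, CC(=O)[O-].[K+]
Why: SN2 displacement of a primary allylic chloride by acetate brings the oxygen in already acylated, so the free hydroxyl that would close onto the cis ester to a methyl tetronate never appears.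

**Step 4**
Reactants: 6 benzyl (E)-4-acetoxy-3-methoxybut-2-enoate
Product: 8 benzyl (Z)-4-acetoxy-2-iodo-3-methoxybut-2-enoate, via iodo-acetoxy adduct 7 (not isolated)
Conditions: NIS (1.2 equiv), AcOH (2 equiv), CH2Cl2, 25 °C, dark; then NEt3, 0 → 25 °C
Reagents that add atoms: N-iodosuccinimide, O=C1CCC(=O)N1I (acetic acid, CC(=O)O, adds to 7 only and leaves again)
Why: Electrophilic α-iodination of a β-alkoxyacrylate by addition of iodine and acetate across the push–pull alkene and base-induced elimination of acetic acid is a known sequence for 3-methoxyacrylates, and C2 is the only nucleophilic carbon of 6.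

**Step 5**
Reactants: 9 hept-1-yne
Product: 11 2-(hept-1-en-2-yl)-4,4,5,5-tetramethyl-1,3,2-dioxaborolane, via vinylalane 10 (not isolated)
Conditions: DIBAL-H (1.3 equiv), NiCl2(dppp) (3 mol %), THF, 0 → 22 °C; then MeOBpin, 0 → 65 °C
Reagents that add atoms: 2-methoxy-4,4,5,5-tetramethyl-1,3,2-dioxaborolane, COB1OC(C)(C)C(C)(C)O1 (DIBAL-H, CC(C)C[AlH]CC(C)C, supplies the aluminium of 10 and only hydrogen to 11)
Why: Nickel-catalysed α-selective (Markovnikov) hydroalumination of a terminal alkyl alkyne places aluminium on the internal carbon, and aluminium-to-boron exchange with the methoxyboronate then gives the 1,1-disubstituted vinylboronate in one pot, a known sequence.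

**Step 6**
Reactants: 8 benzyl (Z)-4-acetoxy-2-iodo-3-methoxybut-2-enoate; 11 2-(hept-1-en-2-yl)-4,4,5,5-tetramethyl-1,3,2-dioxaborolane
Product: 12 benzyl (E)-4-acetoxy-2-(hept-1-en-2-yl)-3-methoxybut-2-enoate
Conditions: Pd(OAc)2 (5 mol %), SPhos (10 mol %), K3PO4 (2 equiv), THF/H2O 10:1, 40 °C, 1.05 equiv of 11
Reagents that add atoms: none
Why: In this Suzuki–Miyaura coupling, oxidative addition of zerovalent palladium into the electron-poor C–I bond should be far faster at 40 °C than ionisation of the hindered allylic acetate, the biaryl phosphine copes with two hindered partners, and the alkene geometry is retained.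

**Step 7**
Reactants: 12 benzyl (E)-4-acetoxy-2-(hept-1-en-2-yl)-3-methoxybut-2-enoate; 13 carbon monoxide
Product: 18 benzyl 4-acetoxy-2-methoxy-6-pentylbenzoate, via Z-dienyl acetate 14 (not isolated), via dienylketene 15 (not isolated), via cyclohexadienone 16 (not isolated), via phenol 17 (not isolated)
Conditions: PdCl2(PPh3)2 (5 mol %), CO (60 atm), Ac2O (2 equiv), NEt3 (2 equiv), toluene, 150 °C, autoclave
Reagents that add atoms: acetic anhydride, CC(=O)OC(C)=O
Why: PdCl2(PPh3)2 (divalent palladium) is reduced in the flask to zerovalent palladium, which ionises the allylic C3'–OAc bond of 12 to a pentadienylpalladium (η3-allyl) complex; CO inserts at the CH2 terminus C3' (first new bond, C3'–C4') and NEt3 takes the now acidic C3'–H from the acylpalladium species to release dienylketene 15. Because C1' bears two carbon groups, one of them has to lie anti in the allyl complex in any case, and η3–η1–η3 exchange through the C1'-bound palladium ester enolate, together with reversible acetate return to the Z isomer 14, brings the heptenyl group cis to C3', so the E geometry of 12 should not block closure. Ring B, a six-membered carbocycle, closes by thermal disrotatory 6π electrocyclisation of 15, the ketene carbon C4' bonding to the unhindered methylene C5' (second new bond), and dienone 16 tautomerises to phenol 17, which Ac2O traps as 18 so that the phenol can neither be O-allylated nor bind the catalyst. The closest known reaction type is the palladium-catalysed cyclocarbonylation of 2,4-pentadienyl acetates and cinnamyl acetates to aryl acetates under this same reagent set, which likewise starts from E alkenes. The selectivity needed is CO insertion at a primary terminus and not at C1', which the fully substituted, ester-bearing C1' secures; insertion at the other primary terminus C5' is harmless, since that ketene closes onto C3' and gives the same arene with CO again between C3' and C5'. No stereocentre is formed, and the substitution pattern of ring B follows from the chain connectivity alone.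

**Step 8**
Reactants: 18 benzyl 4-acetoxy-2-methoxy-6-pentylbenzoate
Product: 17 benzyl 4-hydroxy-2-methoxy-6-pentylbenzoate (now isolated)
Conditions: K2CO3 (0.2 equiv), MeOH, 0 °C
Reagents that add atoms: none
Why: Base-catalysed methanolysis (Zemplén-type transesterification) of an aryl acetate is fast at 0 °C, whereas the benzyl ester flanked by OMe and pentyl is too hindered to exchange.

**Step 9**
Reactants: 19 methyl 2,4-dihydroxy-6-pentylbenzoate (methyl olivetolate)
Product: 20 methyl 2-hydroxy-4-methoxy-6-pentylbenzoate
Conditions: MeI (1.1 equiv), K2CO3 (1.1 equiv), acetone, reflux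
Reagents that add atoms: iodomethane, CI
Why: In this Williamson etherification the C2 hydroxyl is tied up in a hydrogen bond to the ester carbonyl, so one equivalent of MeI should alkylate only the free C4 hydroxyl.

**Step 10**
Reactants: 20 methyl 2-hydroxy-4-methoxy-6-pentylbenzoate
Product: 21 methyl 2-(benzyloxy)-4-methoxy-6-pentylbenzoate
Conditions: BnBr (1.3 equiv), K2CO3 (2 equiv), DMF, 60 °C
Reagents that add atoms: benzyl bromide, BrCc1ccccc1
Why: Williamson benzylation in a dipolar solvent at raised temperature breaks the chelate and alkylates the one remaining phenol.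

**Step 11**
Reactants: 21 methyl 2-(benzyloxy)-4-methoxy-6-pentylbenzoate
Product: 22 2-(benzyloxy)-4-methoxy-6-pentylbenzoic acid
Conditions: KOH, DMSO/H2O, 100 °C; then cold 1 M HCl
Reagents that add atoms: potassium hydroxide, [K+].[OH-]
Why: Saponification of a di-ortho-substituted benzoate needs hot hydroxide in aqueous DMSO, which both ethers tolerate, and cold acidification avoids decarboxylation of the electron-rich acid.

**Step 12**
Reactants: 22 2-(benzyloxy)-4-methoxy-6-pentylbenzoic acid
Product: 23 2-(benzyloxy)-4-methoxy-6-pentylbenzoyl chloride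
Conditions: (COCl)2 (1.5 equiv), cat. DMF, CH2Cl2, 0 → 25 °C; evaporated, used crude
Reagents that add atoms: oxalyl chloride, O=C(Cl)C(=O)Cl
Why: Acid chloride formation under DMF (Vilsmeier-type) catalysis runs at or below room temperature without Lewis acid, so the ortho benzyl ether should survive.

**Step 13**
Reactants: 17 benzyl 4-hydroxy-2-methoxy-6-pentylbenzoate; 23 2-(benzyloxy)-4-methoxy-6-pentylbenzoyl chloride
Product: 24 benzyl 4-{[2-(benzyloxy)-4-methoxy-6-pentylbenzoyl]oxy}-2-methoxy-6-pentylbenzoate
Conditions: NEt3 (2 equiv), DMAP (0.2 equiv), CH2Cl2, 0 → 25 °C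
Reagents that add atoms: none
Why: DMAP-catalysed O-acylation through the acylpyridinium ion overcomes the hindrance of the aroyl chloride, and the C4' phenol is the only free nucleophile in 17.

**Step 14**
Reactants: 24 benzyl 4-{[2-(benzyloxy)-4-methoxy-6-pentylbenzoyl]oxy}-2-methoxy-6-pentylbenzoate
Product: 25 2'-O-methylperlatolic acid
Conditions: H2 (1 atm), 10 % Pd/C, EtOAc, 25 °C
Reagents that add atoms: none
Why: Catalytic hydrogenolysis cleaves the two benzylic C–O bonds (ester and ether) and leaves the aryl ester link, the methyl ethers and both arenes untouched.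

**Compound list**
1 | ethyl 4-chloroacetoacetate | CCOC(=O)CC(=O)CCl | starting material
2 | benzyl alcohol | OCc1ccccc1 | starting material
3 | benzyl 4-chloro-3-oxobutanoate | O=C(CCl)CC(=O)OCc1ccccc1 | intermediate
4 | benzyl 4-chloro-3,3-dimethoxybutanoate | COC(CCl)(CC(=O)OCc1ccccc1)OC | intermediate
5 | benzyl (E)-4-chloro-3-methoxybut-2-enoate | CO/C(CCl)=C/C(=O)OCc1ccccc1 | intermediate
6 | benzyl (E)-4-acetoxy-3-methoxybut-2-enoate | CO/C(COC(C)=O)=C/C(=O)OCc1ccccc1 | intermediate
7 | benzyl 3,4-diacetoxy-2-iodo-3-methoxybutanoate (diastereomer mixture, both centres lost on elimination) | COC(COC(C)=O)(OC(C)=O)C(I)C(=O)OCc1ccccc1 | intermediate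
8 | benzyl (Z)-4-acetoxy-2-iodo-3-methoxybut-2-enoate | CO/C(COC(C)=O)=C(\I)C(=O)OCc1ccccc1 | intermediate
9 | hept-1-yne | C#CCCCCC | starting material
10 | (hept-1-en-2-yl)diisobutylaluminium | C=C(CCCCC)[Al](CC(C)C)CC(C)C | intermediate
11 | 2-(hept-1-en-2-yl)-4,4,5,5-tetramethyl-1,3,2-dioxaborolane | C=C(CCCCC)B1OC(C)(C)C(C)(C)O1 | intermediate
12 | benzyl (E)-4-acetoxy-2-(hept-1-en-2-yl)-3-methoxybut-2-enoate | C=C(CCCCC)/C(C(=O)OCc1ccccc1)=C(OC)/COC(C)=O | intermediate
13 | carbon monoxide | [C-]#[O+] | starting material
14 | benzyl (Z)-4-acetoxy-2-(hept-1-en-2-yl)-3-methoxybut-2-enoate | C=C(CCCCC)/C(C(=O)OCc1ccccc1)=C(OC)\COC(C)=O | intermediate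
15 | benzyl (Z)-2-(hept-1-en-2-yl)-3-methoxy-5-oxopenta-2,4-dienoate (dienylketene) | C=C(CCCCC)/C(C(=O)OCc1ccccc1)=C(OC)\C=C=O | intermediate
16 | benzyl 6-methoxy-4-oxo-2-pentylcyclohexa-1,5-diene-1-carboxylate | O=C1C=C(OC)C(C(=O)OCc2ccccc2)=C(CCCCC)C1 | intermediate
17 | benzyl 4-hydroxy-2-methoxy-6-pentylbenzoate | CCCCCc1cc(O)cc(OC)c1C(=O)OCc1ccccc1 | intermediate
18 | benzyl 4-acetoxy-2-methoxy-6-pentylbenzoate | CCCCCc1cc(OC(C)=O)cc(OC)c1C(=O)OCc1ccccc1 | intermediate
19 | methyl 2,4-dihydroxy-6-pentylbenzoate (methyl olivetolate) | CCCCCc1cc(O)cc(O)c1C(=O)OC | starting material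
20 | methyl 2-hydroxy-4-methoxy-6-pentylbenzoate | CCCCCc1cc(OC)cc(O)c1C(=O)OC | intermediate
21 | methyl 2-(benzyloxy)-4-methoxy-6-pentylbenzoate | CCCCCc1cc(OC)cc(OCc2ccccc2)c1C(=O)OC | intermediate
22 | 2-(benzyloxy)-4-methoxy-6-pentylbenzoic acid | CCCCCc1cc(OC)cc(OCc2ccccc2)c1C(=O)O | intermediate
23 | 2-(benzyloxy)-4-methoxy-6-pentylbenzoyl chloride | CCCCCc1cc(OC)cc(OCc2ccccc2)c1C(=O)Cl | intermediate
24 | benzyl 4-{[2-(benzyloxy)-4-methoxy-6-pentylbenzoyl]oxy}-2-methoxy-6-pentylbenzoate | CCCCCc1cc(OC)cc(OCc2ccccc2)c1C(=O)Oc1cc(CCCCC)c(C(=O)OCc2ccccc2)c(OC)c1 | intermediate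
25 | 2'-O-methylperlatolic acid | CCCCCc1cc(OC)cc(O)c1C(=O)Oc1cc(CCCCC)c(C(=O)O)c(OC)c1 | target

Total step count: 14.
Longest linear sequence: 9 steps (1, 2, 3, 4, 6, 7, 8, 13, 14).

**Steps most likely to fail**

**Step 7.**
- What may go wrong: ionisation of the tetrasubstituted, methoxy-bearing allylic acetate may be slow. Syn–anti exchange may lag behind β-hydride loss from the pentadienylpalladium complex. The diene may polymerise or undergo hydrogen shifts at 150 °C before CO is taken up.
- Fallback: ring B is taken from the aromatic pool, setting out from 19 and coming back at 17.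
  - 19 is allylated at the free C4 hydroxyl (allyl bromide, K2CO3, acetone) to methyl 4-(allyloxy)-2-hydroxy-6-pentylbenzoate F1.
  - The chelated hydroxyl is methylated (MeI, K2CO3, DMF) to methyl 4-(allyloxy)-2-methoxy-6-pentylbenzoate F2.
  - Saponification (KOH, aqueous DMSO, 100 °C) gives 4-(allyloxy)-2-methoxy-6-pentylbenzoic acid F3.
  - The carboxylate is alkylated (BnBr, KHCO3, DMF) to benzyl 4-(allyloxy)-2-methoxy-6-pentylbenzoate F4.
  - Deallylation with Pd(PPh3)4 and morpholine in THF frees phenol 17, which enters step 13.

**Step 6.**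
- What may go wrong: zerovalent palladium may ionise the allylic acetate of 8 or 12 in competition with C–I insertion. The aqueous base may hydrolyse the acetate, and lactonisation would follow. Transmetalation between two hindered partners may be slower than protodeboronation.
- Fallback: a palladium-free, base-free, copper-mediated Stille-type coupling (Liebeskind coupling), setting out from vinylalane 10 and coming back at 12.
  - Iodinolysis of 10 with I2 gives 2-iodohept-1-ene F5.
  - Iodine–lithium exchange (t-BuLi, Et2O, −78 °C) and a Bu3SnCl quench give tributyl(hept-1-en-2-yl)stannane F6.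
  - F6 is joined to 8 with copper thiophene-2-carboxylate, CuO2C(C4H3S) (monovalent copper, 1.5 equiv), in NMP at 0 → 25 °C to give 12. The allylic acetate is inert under these conditions.

**Step 4.**
- What may go wrong: the oxocarbenium ion formed on iodine attack may lose a C4 proton instead of the C2 proton (deconjugation). The enol ether may be demethylated or hydrolysed to an iodo keto ester. The iodide may lose iodine on handling.
- Fallback: the C1'–C2' bond is made by Claisen acylation instead, so no vinyl halide is needed. This sets out from 11 and comes back at 12.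
  - 11 is coupled with benzyl bromoacetate (Pd(OAc)2, P(o-tol)3, K3PO4, THF/H2O) to benzyl 3-methyleneoctanoate F7.
  - The lithium dienolate of F7 (LiHMDS, 2 equiv, THF, −78 °C) is C-acylated at the α-carbon with acetoxyacetyl chloride to benzyl 4-acetoxy-2-(hept-1-en-2-yl)-3-oxobutanoate F8.
  - O-methylation of the enolate of F8 with a hard electrophile (Me2SO4, Cs2CO3, DMF) gives 12. Any 14 formed with it is equally usable in step 7.

**Further compounds**
F1 | step 7 | methyl 4-(allyloxy)-2-hydroxy-6-pentylbenzoate | C=CCOc1cc(O)c(C(=O)OC)c(CCCCC)c1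
F2 | step 7 | methyl 4-(allyloxy)-2-methoxy-6-pentylbenzoate | C=CCOc1cc(OC)c(C(=O)OC)c(CCCCC)c1
F3 | step 7 | 4-(allyloxy)-2-methoxy-6-pentylbenzoic acid | C=CCOc1cc(OC)c(C(=O)O)c(CCCCC)c1
F4 | step 7 | benzyl 4-(allyloxy)-2-methoxy-6-pentylbenzoate | C=CCOc1cc(OC)c(C(=O)OCc2ccccc2)c(CCCCC)c1
F5 | step 6 | 2-iodohept-1-ene | C=C(I)CCCCC
F6 | step 6 | tributyl(hept-1-en-2-yl)stannane | C=C(CCCCC)[Sn](CCCC)(CCCC)CCCC
F7 | step 4 | benzyl 3-methyleneoctanoate | C=C(CCCCC)CC(=O)OCc1ccccc1
F8 | step 4 | benzyl 4-acetoxy-2-(hept-1-en-2-yl)-3-oxobutanoate (racemic, configurationally labile) | C=C(CCCCC)C(C(=O)COC(C)=O)C(=O)OCc1ccccc1
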